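**Retrosynthetic overview**

1. The target is reached from a ring A precursor that carries the C4 oxygen as a triisopropylsilyl ether and the C3 formyl carbon as a diethyl acetal.
2. The strategy rests on ring A, a pentasubstituted benzene (C1 depside carbonyl, C2–OH, C3–CHO, C4–OH, C6–CH3, C5–H), that is, a resorcinol with the formyl carbon between the two oxygens. It is cut at C2–C3, C4–C5 and C1–C2 into a vinylketene (C2, C5, C6, C1) and an oxygenated alkyne (C3, C4): a Danheiser benzannulation of an α'-diazo enone with a siloxyalkyne.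
3. The diazo enone already carries ring B as its aryl ester. It comes from the corresponding methyl ketone by detrifluoroacetylative diazo transfer, and the methyl ketone from a Wittig product of butane-2,3-dione and the ring B phenol.
4. Ring B is taken intact from atraric acid (C4 benzylation, C2 methylation, hydrogenolysis). The siloxyalkyne is made in one step from 3,3-diethoxyprop-1-yne.
5. Ring order: ring B is purchased; ring A is the only ring formed, in step 9.

Key step: step 9

Remark: the formyl group is carried as a diethyl acetal because 3,3-diethoxyprop-1-yne is the commercial alkyne. Ring A is numbered C1 (depside carbonyl), C2 (OH), C3 (CHO), C4 (OH), C5 (H), C6 (CH3); ring B positions are primed.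

**Route**

Step 1
Reactants: 1 methyl 2,4-dihydroxy-3,6-dimethylbenzoate (atraric acid)
Product: 2 methyl 4-(benzyloxy)-2-hydroxy-3,6-dimethylbenzoate
Conditions: BnBr (1.05 equiv), K2CO3, acetone, reflux
Reagents that add atoms: benzyl bromide, BrCc1ccccc1
Why: Williamson etherification; the C2' hydroxyl is hydrogen-bonded to the ester carbonyl and flanked by the C3' methyl, so one equivalent of benzyl bromide should alkylate only the free, more acidic C4' hydroxyl.

Step 2
Reactants: 2 methyl 4-(benzyloxy)-2-hydroxy-3,6-dimethylbenzoate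
Product: 3 methyl 4-(benzyloxy)-2-methoxy-3,6-dimethylbenzoate
Conditions: MeI (excess), K2CO3, DMF, 60 °C
Reagents that add atoms: iodomethane, CI
Why: Williamson methylation of the remaining chelated, hindered C2' phenol, which should proceed with excess iodomethane in warm DMF now that the C4' oxygen is blocked.

Step 3
Reactants: 3 methyl 4-(benzyloxy)-2-methoxy-3,6-dimethylbenzoate
Product: 4 methyl 4-hydroxy-2-methoxy-3,6-dimethylbenzoate (ring B phenol)
Conditions: H2 (1 atm), 10% Pd/C, EtOAc, rt
Reagents that add atoms: none
Why: Hydrogenolysis of the benzyl ether over Pd/C frees the C4' phenol while the methyl ether, the methyl ester and the aryl methyls are inert.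

Step 4
Reactants: 5 butane-2,3-dione; 6 tert-butyl (triphenylphosphoranylidene)acetate
Product: 7 tert-butyl (2E)-3-methyl-4-oxopent-2-enoate
Conditions: 5 (3 equiv), CH2Cl2, 0 °C to rt
Reagents that add atoms: none
Why: Wittig olefination of one carbonyl of the activated 1,2-diketone by the stabilised ylide; excess volatile diketone suppresses double olefination, and the stabilised ylide with its bulky ester should give mainly the E alkene (acetyl trans to ester), the minor Z isomer being removed by chromatography.

Step 5
Reactants: 7 tert-butyl (2E)-3-methyl-4-oxopent-2-enoate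
Product: 8 (2E)-3-methyl-4-oxopent-2-enoic acid
Conditions: CF3CO2H, CH2Cl2, rt
Reagents that add atoms: none
Why: Acidolysis of the tert-butyl ester (loss of isobutene through the tert-butyl cation) leaves ketone and alkene untouched, and the E acid cannot close to a hydroxybutenolide.

Step 6
Reactants: 4 methyl 4-hydroxy-2-methoxy-3,6-dimethylbenzoate; 8 (2E)-3-methyl-4-oxopent-2-enoic acid
Product: 9 methyl 2-methoxy-3,6-dimethyl-4-{[(2E)-3-methyl-4-oxopent-2-enoyl]oxy}benzoate
Conditions: DCC, DMAP (cat.), CH2Cl2, 0 °C to rt
Reagents that add atoms: none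
Why: Steglich esterification; the O-acylisourea formed with DCC is relayed by DMAP to an acylpyridinium ion that acylates the only free hydroxyl of 4, and the mild conditions should keep the E enone intact.

Step 7
Reactants: 9 methyl 2-methoxy-3,6-dimethyl-4-{[(2E)-3-methyl-4-oxopent-2-enoyl]oxy}benzoate
Product: 11 methyl 4-{[(2E)-5-diazo-3-methyl-4-oxopent-2-enoyl]oxy}-2-methoxy-3,6-dimethylbenzoate, via trifluoroacetyl diketone 10 (not isolated)
Conditions: LiN(SiMe3)2, THF, −78 °C (9 added to the base); CF3CO2CH2CF3, −78 °C; dilute HCl work-up; then MsN3, Et3N, H2O (1 equiv), MeCN, rt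
Reagents that add atoms: methanesulfonyl azide, CS(=O)(=O)N=[N+]=[N-] (the two diazo nitrogens); 2,2,2-trifluoroethyl trifluoroacetate, O=C(OCC(F)(F)F)C(F)(F)F (trifluoroacetyl group of intermediate 10 only, lost again)
Why: Detrifluoroacetylative diazo transfer: LiN(SiMe3)2 at −78 °C deprotonates the only enolisable position of the ketone (the C5 methyl) without touching the benzylic methyls or the aryl ester, Claisen acylation gives the activated 1,3-diketone 10, and MsN3 with Et3N transfers N2 with loss of the trifluoroacetyl group; this route avoids acylating diazomethane, which would add as a 1,3-dipole across the electron-poor alkene.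

Step 8
Reactants: 12 3,3-diethoxyprop-1-yne
Product: 15 3,3-diethoxy-1-[(triisopropylsilyl)oxy]prop-1-yne, via lithium acetylide 13 (not isolated), via lithium ynolate 14 (not isolated)
Conditions: LiN(SiMe3)2 (2.2 equiv), t-BuOOH (anhydrous, 1.1 equiv), THF, −78 to 0 °C; then i-Pr3SiOTf, −78 °C to rt; isolation on Et3N-deactivated silica
Reagents that add atoms: tert-butyl hydroperoxide, CC(C)(C)OO (the ynol oxygen); triisopropylsilyl trifluoromethanesulfonate, CC(C)[Si](C(C)C)(C(C)C)OS(=O)(=O)C(F)(F)F; lithium bis(trimethylsilyl)amide, [Li]N([Si](C)(C)C)[Si](C)(C)C (lithium of intermediates 13 and 14 only)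
Why: The lithium acetylide attacks the peroxide oxygen of t-BuOOLi (electrophilic oxygen transfer) to give the lithium ynolate, which the bulky silyl triflate should silylate on oxygen and not on carbon, and the basic medium protects the acetal.

Step 9
Reactants: 11 methyl 4-{[(2E)-5-diazo-3-methyl-4-oxopent-2-enoyl]oxy}-2-methoxy-3,6-dimethylbenzoate; 15 3,3-diethoxy-1-[(triisopropylsilyl)oxy]prop-1-yne
Product: 19 methyl 4-({3-(diethoxymethyl)-2-hydroxy-6-methyl-4-[(triisopropylsilyl)oxy]benzoyl}oxy)-2-methoxy-3,6-dimethylbenzoate, via vinylketene 16 (not isolated), via vinylcyclobutenone 17 (not isolated), via dienylketene 18 (not isolated)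
Conditions: hν (365 nm), 15 (1.5 equiv), degassed ClCH2CH2Cl, base-washed glassware, rt; then 80 °C
Reagents that add atoms: none
Why: Irradiation expels N2 from 11 and the alkenyl group migrates (photochemical Wolff rearrangement) to give vinylketene 16, which the electron-rich alkyne traps in a regioselective (2+2) cycloaddition: the alkyne carbon remote from oxygen bonds to the ketene carbonyl carbon (new C2–C3 bond) and the oxygen-bearing carbon bonds to the former diazo carbon (new C4–C5 bond), giving racemic 4-alkenylcyclobutenone 17. Heating opens 17 by reversible 4π electrocyclic cleavage of the C2–C5 bond to dienylketene 18, and ring A then closes by thermal disrotatory 6π electrocyclisation of the ketene carbon onto the ester-bearing alkene carbon (new C1–C2 bond), after which the cyclohexadienone tautomerises to the C2 phenol. This is the Danheiser benzannulation in its diazoketone form, which is established for α'-diazo enones combined with siloxyalkynes to give monosilylated resorcinols. No stereocentre remains in 19, since the single centre of 17 is lost on ring opening. The step needs (a) head-to-tail regiochemistry, secured by the polarisation of the siloxyalkyne, (b) the E alkene of 11, which places hydrogen and not the ester on the inside of the 6π terminus, and (c) selective excitation of the diazo enone, for which light near 365 nm is chosen so that the aryl ester should not undergo photo-Fries rearrangement.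

Step 10
Reactants: 19 methyl 4-({3-(diethoxymethyl)-2-hydroxy-6-methyl-4-[(triisopropylsilyl)oxy]benzoyl}oxy)-2-methoxy-3,6-dimethylbenzoate
Product: 21 methyl 4-[(3-formyl-2,4-dihydroxy-6-methylbenzoyl)oxy]-2-methoxy-3,6-dimethylbenzoate (2'-O-methylatranorin), via phenol acetal 20 (not isolated)
Conditions: Bu4NF, AcOH, THF, 0 °C; then 1 M aq. HCl, rt
Reagents that add atoms: water, O
Why: Fluoride cleaves the aryl silyl ether (strong Si–F bond, phenoxide leaving group, acetic acid buffer protecting the depside ester), and dilute aqueous acid then hydrolyses the acetal, activated by the two ortho hydroxyls, to the chelated C3 aldehyde without touching either ester.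

**Compound list**

1 | methyl 2,4-dihydroxy-3,6-dimethylbenzoate (atraric acid) | COC(=O)c1c(C)cc(O)c(C)c1O | starting material
2 | methyl 4-(benzyloxy)-2-hydroxy-3,6-dimethylbenzoate | COC(=O)c1c(C)cc(OCc2ccccc2)c(C)c1O | intermediate
3 | methyl 4-(benzyloxy)-2-methoxy-3,6-dimethylbenzoate | COC(=O)c1c(C)cc(OCc2ccccc2)c(C)c1OC | intermediate
4 | methyl 4-hydroxy-2-methoxy-3,6-dimethylbenzoate | COC(=O)c1c(C)cc(O)c(C)c1OC | intermediate
5 | butane-2,3-dione | CC(=O)C(C)=O | starting material
6 | tert-butyl (triphenylphosphoranylidene)acetate | CC(C)(C)OC(=O)C=P(c1ccccc1)(c1ccccc1)c1ccccc1 | starting material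
7 | tert-butyl (2E)-3-methyl-4-oxopent-2-enoate | CC(=O)/C(C)=C/C(=O)OC(C)(C)C | intermediate
8 | (2E)-3-methyl-4-oxopent-2-enoic acid | CC(=O)/C(C)=C/C(=O)O | intermediate
9 | methyl 2-methoxy-3,6-dimethyl-4-{[(2E)-3-methyl-4-oxopent-2-enoyl]oxy}benzoate | CC(=O)/C(C)=C/C(=O)Oc1cc(C)c(C(=O)OC)c(OC)c1C | intermediate
10 | methyl 2-methoxy-3,6-dimethyl-4-{[(2E)-7,7,7-trifluoro-3-methyl-4,6-dioxohept-2-enoyl]oxy}benzoate | O=C(CC(=O)/C(C)=C/C(=O)Oc1cc(C)c(C(=O)OC)c(OC)c1C)C(F)(F)F | intermediate
11 | methyl 4-{[(2E)-5-diazo-3-methyl-4-oxopent-2-enoyl]oxy}-2-methoxy-3,6-dimethylbenzoate | [N-]=[N+]=CC(=O)/C(C)=C/C(=O)Oc1cc(C)c(C(=O)OC)c(OC)c1C | intermediate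
12 | 3,3-diethoxyprop-1-yne | C#CC(OCC)OCC | starting material
13 | (3,3-diethoxyprop-1-yn-1-yl)lithium | [Li]C#CC(OCC)OCC | intermediate
14 | lithium 3,3-diethoxyprop-1-yn-1-olate | [Li]OC#CC(OCC)OCC | intermediate
15 | 3,3-diethoxy-1-[(triisopropylsilyl)oxy]prop-1-yne | CCOC(OCC)C#CO[Si](C(C)C)(C(C)C)C(C)C | intermediate
16 | methyl 2-methoxy-3,6-dimethyl-4-{[(2E)-3-methyl-5-oxopenta-2,4-dienoyl]oxy}benzoate (vinylketene) | O=C=C/C(C)=C/C(=O)Oc1cc(C)c(C(=O)OC)c(OC)c1C | intermediate
17 | ring B aryl (2E)-3-{3-(diethoxymethyl)-4-oxo-2-[(triisopropylsilyl)oxy]cyclobut-2-en-1-yl}but-2-enoate (racemic) | O=C1C(C(OCC)OCC)=C(O[Si](C(C)C)(C(C)C)C(C)C)C1/C(C)=C/C(=O)Oc2cc(C)c(C(=O)OC)c(OC)c2C | intermediate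
18 | ring B aryl 6-(diethoxymethyl)-3-methyl-7-oxo-5-[(triisopropylsilyl)oxy]hepta-2,4,6-trienoate (dienylketene; ketene carbon and alkenyl group cis across the central double bond, chain and ester trans across the terminal one) | O=C=C(C(OCC)OCC)/C(O[Si](C(C)C)(C(C)C)C(C)C)=C\C(C)=C\C(=O)Oc1cc(C)c(C(=O)OC)c(OC)c1C | intermediate
19 | methyl 4-({3-(diethoxymethyl)-2-hydroxy-6-methyl-4-[(triisopropylsilyl)oxy]benzoyl}oxy)-2-methoxy-3,6-dimethylbenzoate | CCOC(OCC)c1c(O)c(C(=O)Oc2cc(C)c(C(=O)OC)c(OC)c2C)c(C)cc1O[Si](C(C)C)(C(C)C)C(C)C | intermediate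
20 | methyl 4-{[3-(diethoxymethyl)-2,4-dihydroxy-6-methylbenzoyl]oxy}-2-methoxy-3,6-dimethylbenzoate | CCOC(OCC)c1c(O)c(C(=O)Oc2cc(C)c(C(=O)OC)c(OC)c2C)c(C)cc1O | intermediate
21 | methyl 4-[(3-formyl-2,4-dihydroxy-6-methylbenzoyl)oxy]-2-methoxy-3,6-dimethylbenzoate (2'-O-methylatranorin) | COC(=O)c1c(C)cc(OC(=O)c2c(C)cc(O)c(C=O)c2O)c(C)c1OC | target

**Step count**

Total: 10 steps. Longest linear sequence: 7 steps (1, 2, 3, 6, 7, 9, 10, from atraric acid). Steps 4–5 and step 8 are side branches.

**Steps most likely to fail**

Step 9 (benzannulation). Competing photochemistry may consume the material: photo-Fries rearrangement of the aryl ester, or light-induced E/Z isomerisation of the enoate that would put the ester on the inside of the 6π terminus. The ketene may also be lost before the alkyne traps it, by dimerisation of the electron-poor vinylketene or O-acylation of the phenolic product, and traces of acid may ionise the propargylic acetal of the siloxyalkyne. The fallback sets out from 4 and comes back at 21; ring A is brought in as a preformed benzoic acid (classical depside esterification) and the formyl group is introduced last. Purchased ethyl 2,4-dihydroxy-6-methylbenzoate F1 would be benzylated on both hydroxyls (BnBr, K2CO3, DMF, 60 °C) to ethyl 2,4-bis(benzyloxy)-6-methylbenzoate F2 and saponified (KOH, aqueous DMSO, 90 °C) to 2,4-bis(benzyloxy)-6-methylbenzoic acid F3. Condensation of F3 with phenol 4 through the mixed trifluoroacetic anhydride ((CF3CO)2O, toluene, rt) would give the dibenzyl depside F4, and hydrogenolysis (H2, Pd/C, EtOAc) the ring A resorcinol depside F5. Rieche formylation (Cl2CHOMe, TiCl4, CH2Cl2, −20 to 0 °C, then dilute HCl) should place the aldehyde at C3, between the two titanium-bound phenol oxygens, to give 21; a C5 regioisomer would have to be separated.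

Step 7 (diazo transfer). The lithium enolate of 9 may add to the doubly activated alkene or to the aryl ester of a second molecule (oligomerisation, acyl transfer) before it is trifluoroacetylated, and the aryl ester may be cleaved during the amine/water stage. The fallback sets out from 9 and comes back at 11 without any lithium enolate. Soft enolisation (Me3SiOTf, Et3N, CH2Cl2, 0 °C) would give the 2-silyloxydiene methyl 2-methoxy-3,6-dimethyl-4-({(2E)-3-methyl-4-[(trimethylsilyl)oxy]penta-2,4-dienoyl}oxy)benzoate F6, and NBS (THF, −78 °C) the bromomethyl ketone methyl 4-{[(2E)-5-bromo-3-methyl-4-oxopent-2-enoyl]oxy}-2-methoxy-3,6-dimethylbenzoate F7. N,N'-Ditosylhydrazine with DBU (THF, 0 °C) would then convert the bromide into diazoketone 11 by N-alkylation and twofold sulfinate elimination.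

Step 8 (siloxyalkyne). Oxygen transfer to the less nucleophilic acetal-bearing acetylide may be incomplete, silylation may go to carbon (silylketene formation), and the propargylic acetal may ionise during isolation. In the fallback the ynolate is made by Kowalski ester homologation instead of acetylide oxidation. This sequence consumes no numbered compound of the route: purchased ethyl diethoxyacetate F8 replaces 12, and it comes back at 14. Addition of F8 to LiCHBr2 (CH2Br2, lithium 2,2,6,6-tetramethylpiperidide, THF, −78 °C) followed by LiN(SiMe3)2 would give lithium 1,1-dibromo-3,3-diethoxyprop-1-en-2-olate F9. n-BuLi (−78 °C to rt) would trigger bromine–lithium exchange and 1,2-shift to the lithium ynolate 14, which is silylated as in step 8 to give 15.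

**Further compounds**

F1 | step 9 | ethyl 2,4-dihydroxy-6-methylbenzoate (purchased) | CCOC(=O)c1c(C)cc(O)cc1O
F2 | step 9 | ethyl 2,4-bis(benzyloxy)-6-methylbenzoate | CCOC(=O)c1c(C)cc(OCc2ccccc2)cc1OCc1ccccc1
F3 | step 9 | 2,4-bis(benzyloxy)-6-methylbenzoic acid | OC(=O)c1c(C)cc(OCc2ccccc2)cc1OCc1ccccc1
F4 | step 9 | methyl 4-{[2,4-bis(benzyloxy)-6-methylbenzoyl]oxy}-2-methoxy-3,6-dimethylbenzoate | COC(=O)c1c(C)cc(OC(=O)c2c(C)cc(OCc3ccccc3)cc2OCc2ccccc2)c(C)c1OC
F5 | step 9 | methyl 4-[(2,4-dihydroxy-6-methylbenzoyl)oxy]-2-methoxy-3,6-dimethylbenzoate | COC(=O)c1c(C)cc(OC(=O)c2c(C)cc(O)cc2O)c(C)c1OC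
F6 | step 7 | methyl 2-methoxy-3,6-dimethyl-4-({(2E)-3-methyl-4-[(trimethylsilyl)oxy]penta-2,4-dienoyl}oxy)benzoate | C=C(O[Si](C)(C)C)/C(C)=C/C(=O)Oc1cc(C)c(C(=O)OC)c(OC)c1C
F7 | step 7 | methyl 4-{[(2E)-5-bromo-3-methyl-4-oxopent-2-enoyl]oxy}-2-methoxy-3,6-dimethylbenzoate | BrCC(=O)/C(C)=C/C(=O)Oc1cc(C)c(C(=O)OC)c(OC)c1C
F8 | step 8 | ethyl diethoxyacetate (purchased) | CCOC(=O)C(OCC)OCC
F9 | step 8 | lithium 1,1-dibromo-3,3-diethoxyprop-1-en-2-olate | [Li]OC(=C(Br)Br)C(OCC)OCC
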